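The piperidine is cut at C6′, the only unsubstituted methylene next to nitrogen, which lies between N1′ and C5′ and is supplied by carbon monoxide. A rhodium-catalysed intramolecular hydroaminomethylation of a homoallylic N-methylamine forms the C5′–C6′ and N1′–C6′ bonds and closes the six-membered ring in one operation, without touching the C2′ stereocentre. The precursor already holds N1′ with its methyl group, C2′ (R, set by allylation of a tert-butanesulfinyl imine) bearing the 2,4,6-trimethoxyphenyl ring that becomes the flavone A ring, and the allyl unit C3′–C5′. Acetylation, Claisen condensation, cyclodehydration and ether cleavage then complete the flavone.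

Key step: step 5

Remark: piperidine atoms are numbered N1′, C2′ (aryl-bearing, R in the target) to C6′, and flavone atoms as in 4H-chromen-4-one; the sense of induction in step 2 is assigned from the chelated chair model, which calls for the S-configured sulfinamide.

Step 1
Reactants: 1 2,4,6-trimethoxybenzaldehyde; 2 (S)-2-methylpropane-2-sulfinamide
Product: 3 (S)-2-methyl-N-[(E)-(2,4,6-trimethoxyphenyl)methylidene]propane-2-sulfinamide
Conditions: Ti(OEt)4 (2 equiv), THF, 65 °C
Reagents that add atoms: none
Why: Titanium-mediated condensation of an aldehyde with a tert-butanesulfinamide (Ellman imine formation), in which Ti(OEt)4 activates the electron-rich, hindered aldehyde and takes up the water, and the aldimine should form as the E isomer only.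

Step 2
Reactants: 3 (S)-2-methyl-N-[(E)-(2,4,6-trimethoxyphenyl)methylidene]propane-2-sulfinamide; 4 allylmagnesium bromide
Product: 5 (S)-2-methyl-N-[(1R)-1-(2,4,6-trimethoxyphenyl)but-3-en-1-yl]propane-2-sulfinamide
Conditions: allylMgBr (1 M in Et2O, 2 equiv), CH2Cl2, −78 °C; sat. aq. NH4Cl
Reagents that add atoms: none
Why: Diastereoselective Grignard addition to an N-sulfinyl aldimine, in which magnesium bound to the sulfinyl oxygen in the non-coordinating solvent delivers allyl through a six-membered chair with tert-butyl equatorial, so that the S-configured sulfur directs attack to the Re face of C=N and sets the 1R centre (C2′ of the target), the minor diastereomer being removable by chromatography.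

Step 3
Reactants: 5 (S)-2-methyl-N-[(1R)-1-(2,4,6-trimethoxyphenyl)but-3-en-1-yl]propane-2-sulfinamide
Product: 6 (S)-N,2-dimethyl-N-[(1R)-1-(2,4,6-trimethoxyphenyl)but-3-en-1-yl]propane-2-sulfinamide
Conditions: NaH (1.5 equiv), MeI (2 equiv), DMF, 0 °C → rt
Reagents that add atoms: iodomethane, CI
Why: N-alkylation of a sulfinamide anion, in which the N–H is the only acidic site, methyl iodide is the least demanding electrophile for the hindered nitrogen, and neither stereocentre takes part.

Step 4
Reactants: 6 (S)-N,2-dimethyl-N-[(1R)-1-(2,4,6-trimethoxyphenyl)but-3-en-1-yl]propane-2-sulfinamide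
Product: 7 (1R)-N-methyl-1-(2,4,6-trimethoxyphenyl)but-3-en-1-amine
Conditions: HCl (4 M in dioxane, 2.5 equiv), MeOH, 0 °C, 30 min; then aq. NaOH, CH2Cl2 extraction
Reagents that add atoms: none
Why: Acidic methanolysis of the N–S bond (standard removal of the tert-butanesulfinyl auxiliary), kept cold and brief with little excess acid so that the electron-rich benzylic C–N bond does not ionise, after which base liberates the secondary amine.

Step 5
Reactants: 7 (1R)-N-methyl-1-(2,4,6-trimethoxyphenyl)but-3-en-1-amine; 8 carbon monoxide
Product: 11 (2R)-1-methyl-2-(2,4,6-trimethoxyphenyl)piperidine, via amino aldehyde 9 (not isolated), via cyclic enamine 10 (not isolated)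
Conditions: [Rh(cod)2]BF4 (1 mol %), Xantphos (4 mol %), CO (7 bar), H2 (33 bar), toluene/MeOH 1:1, 100 °C
Reagents that add atoms: none
Why: Rhodium hydride adds across the terminal C4′=C5′ alkene with the metal on C5′, CO inserts and hydrogenolysis releases linear amino aldehyde 9, whose carbonyl carbon is C6′. The secondary amine N1′ then attacks this carbonyl in a 6-exo-trig closure (N1′–C6′ bond), and loss of water gives the endocyclic enamine 10, in equilibrium with its iminium ion, which the same rhodium hydride hydrogenates to the N-methylpiperidine. The closest known chemistry is rhodium/Xantphos hydroaminomethylation of terminal alkenes with secondary amines and its intramolecular form on amino alkenes. No stereocentre is created, and C2′ lies outside the C5′=C6′ enamine and stays R as a neutral amine carbon under these near-neutral conditions. The step needs linear rather than branched hydroformylation, since the branched aldehyde would close to a 2-aryl-4-methylpyrrolidine; the wide-bite-angle diphosphine on a monosubstituted alkene enforces anti-Markovnikov addition, and the bulky di-ortho-methoxyaryl group beside nitrogen makes the amine a poor directing ligand, so chelation-driven branched insertion should be disfavoured.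

Step 6
Reactants: 11 (2R)-1-methyl-2-(2,4,6-trimethoxyphenyl)piperidine
Product: 13 1-[2-hydroxy-4,6-dimethoxy-3-[(2R)-1-methylpiperidin-2-yl]phenyl]ethan-1-one, via trimethoxy ketone 12 (not isolated)
Conditions: BF3·OEt2 (6 equiv), then Ac2O (3 equiv), CH2Cl2, 0 °C → rt; aq. NaOH, MeOH work-up
Reagents that add atoms: acetic anhydride, CC(=O)OC(C)=O
Why: Friedel–Crafts acetylation at the free ring position (the two are equivalent) followed in the same pot by boron-chelate-assisted cleavage of an ortho methyl ether, in which the ether wedged between the acetyl and piperidinyl groups is twisted out of the ring plane, hence more Lewis basic, and should be the one lost, placing the phenol where O1 of the flavone must sit, while the amine is masked as its BF3 adduct before the anhydride is added so that nitrogen is not acylated.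

Step 7
Reactants: 13 1-[2-hydroxy-4,6-dimethoxy-3-[(2R)-1-methylpiperidin-2-yl]phenyl]ethan-1-one; 14 methyl benzoate
Product: 16 5,7-dimethoxy-8-[(2R)-1-methylpiperidin-2-yl]-2-phenyl-4H-chromen-4-one, via beta-diketone 15 (not isolated)
Conditions: NaH (5 equiv), DMF, 0 °C → rt; then conc. HCl, rt → 50 °C; aq. Na2CO3 work-up
Reagents that add atoms: none
Why: Crossed Claisen condensation of the phenoxide–enolate dianion with the non-enolisable ester gives the 1,3-diketone (the same compound a Baker–Venkataraman rearrangement would deliver), and acid-catalysed cyclodehydration closes the pyranone, the protonated amine on an acyl-deactivated ring being expected to hold its C2′ configuration in the mild acid.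

Step 8
Reactants: 16 5,7-dimethoxy-8-[(2R)-1-methylpiperidin-2-yl]-2-phenyl-4H-chromen-4-one
Product: 17 5,7-dihydroxy-8-[(2R)-1-methylpiperidin-2-yl]-2-phenyl-4H-chromen-4-one
Conditions: BBr3 (8 equiv), CH2Cl2, −78 °C → rt; MeOH quench; aq. NaHCO3 to pH 7–8
Reagents that add atoms: none
Why: Boron tribromide cleavage of both aryl methyl ethers, the 5-ether helped by chelation to the C4 carbonyl and the crowded 7-ether by strain relief, with excess reagent because the amine binds one equivalent, and at low temperature so that neither acid-driven flavone ring isomerisation nor reversible opening of the benzylic C–N bond should disturb C2′.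

Compound list
1 | 2,4,6-trimethoxybenzaldehyde | COc1cc(OC)c(C=O)c(OC)c1 | starting material
2 | (S)-2-methylpropane-2-sulfinamide | CC(C)(C)[S@](=O)N | starting material
3 | (S)-2-methyl-N-[(E)-(2,4,6-trimethoxyphenyl)methylidene]propane-2-sulfinamide | CC(C)(C)[S@](=O)/N=C/c1c(OC)cc(OC)cc1OC | intermediate
4 | allylmagnesium bromide | C=CC[Mg]Br | starting material
5 | (S)-2-methyl-N-[(1R)-1-(2,4,6-trimethoxyphenyl)but-3-en-1-yl]propane-2-sulfinamide | CC(C)(C)[S@](=O)N[C@H](CC=C)c1c(OC)cc(OC)cc1OC | intermediate
6 | (S)-N,2-dimethyl-N-[(1R)-1-(2,4,6-trimethoxyphenyl)but-3-en-1-yl]propane-2-sulfinamide | CC(C)(C)[S@](=O)N(C)[C@H](CC=C)c1c(OC)cc(OC)cc1OC | intermediate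
7 | (1R)-N-methyl-1-(2,4,6-trimethoxyphenyl)but-3-en-1-amine | CN[C@H](CC=C)c1c(OC)cc(OC)cc1OC | intermediate
8 | carbon monoxide | [C-]#[O+] | starting material
9 | (5R)-5-(methylamino)-5-(2,4,6-trimethoxyphenyl)pentanal | CN[C@H](CCCC=O)c1c(OC)cc(OC)cc1OC | intermediate
10 | (2R)-1-methyl-2-(2,4,6-trimethoxyphenyl)-1,2,3,4-tetrahydropyridine | CN1C=CCC[C@@H]1c1c(OC)cc(OC)cc1OC | intermediate
11 | (2R)-1-methyl-2-(2,4,6-trimethoxyphenyl)piperidine | CN1CCCC[C@@H]1c1c(OC)cc(OC)cc1OC | intermediate
12 | 1-[2,4,6-trimethoxy-3-[(2R)-1-methylpiperidin-2-yl]phenyl]ethan-1-one | CN1CCCC[C@@H]1c1c(OC)c(C(C)=O)c(OC)cc1OC | intermediate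
13 | 1-[2-hydroxy-4,6-dimethoxy-3-[(2R)-1-methylpiperidin-2-yl]phenyl]ethan-1-one | CN1CCCC[C@@H]1c1c(O)c(C(C)=O)c(OC)cc1OC | intermediate
14 | methyl benzoate | COC(=O)c1ccccc1 | starting material
15 | 1-[2-hydroxy-4,6-dimethoxy-3-[(2R)-1-methylpiperidin-2-yl]phenyl]-3-phenylpropane-1,3-dione | CN1CCCC[C@@H]1c1c(O)c(C(=O)CC(=O)c2ccccc2)c(OC)cc1OC | intermediate
16 | 5,7-dimethoxy-8-[(2R)-1-methylpiperidin-2-yl]-2-phenyl-4H-chromen-4-one | CN1CCCC[C@@H]1c1c(OC)cc(OC)c2c(=O)cc(-c3ccccc3)oc12 | intermediate
17 | 5,7-dihydroxy-8-[(2R)-1-methylpiperidin-2-yl]-2-phenyl-4H-chromen-4-one | CN1CCCC[C@@H]1c1c(O)cc(O)c2c(=O)cc(-c3ccccc3)oc12 | target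

Total step count: 8
Longest linear sequence: 8 steps (1 to 17)

Steps most likely to fail

Step 5. What may go wrong: nitrogen-directed insertion to the branched aldehyde and hence five-membered ring closure, capture of the acyl-rhodium by nitrogen before hydrogenolysis (lactam formation), migration of the double bond along the chain, or stalling at the enamine stage. The fallback replaces carbonylation by ring-closing metathesis and sets out from 7. N-Acylation with acryloyl chloride (Et3N, CH2Cl2, 0 °C) should give N-methyl-N-[(1R)-1-(2,4,6-trimethoxyphenyl)but-3-en-1-yl]prop-2-enamide F1. A second-generation Grubbs catalyst (CH2Cl2, 40 °C) should close it, with loss of ethylene, to (6R)-1-methyl-6-(2,4,6-trimethoxyphenyl)-5,6-dihydropyridin-2(1H)-one F2. Hydrogenation of the conjugated alkene (H2, Pd/C, EtOAc, rt) should give (6R)-1-methyl-6-(2,4,6-trimethoxyphenyl)piperidin-2-one F3, and LiAlH4 (THF, reflux) should reduce the lactam, coming back to the route at 11. In this variant C5′ and C6′ derive from the acryloyl unit.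

Step 6. What may go wrong: cleavage of the less hindered ortho ether in place of the hindered one, which would lead into the 6-substituted flavone series, or acylation at nitrogen followed by opening of the piperidine at the benzylic C–N bond in the Lewis-acidic anhydride medium. The fallback replaces electrophilic substitution by directed metalation and separates ketone formation from ether cleavage; it sets out from 11. n-BuLi/TMEDA (THF, 0 °C) should remove the ring proton flanked by two methoxy groups to give [2,4,6-trimethoxy-3-[(2R)-1-methylpiperidin-2-yl]phenyl]lithium F4. Quenching with N-methoxy-N-methylacetamide (−78 °C → rt) should give ketone 12, this time isolated without any acid. BCl3 (2.5 equiv, CH2Cl2, −78 → 0 °C), which cleaves only an ether ortho to a carbonyl group through a six-membered boron chelate and prefers the out-of-plane one, should then give 13, where the fallback rejoins the route.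

Step 8. What may go wrong: stalling after the first ether because the 7-ether next to the boron-complexed amine is slow to cleave, or erosion of the C2′ configuration through reversible benzylic C–N opening once the ortho and para phenols are free in the acidic boron medium. The fallback is anionic dealkylation and sets out from 16. Sodium ethanethiolate (6 equiv, DMF, 110 °C; then aq. NH4Cl to pH 7) should remove both methyl groups by SN2 attack at carbon, the flavone oxygens leaving as vinylogous carboxylates, with neither acid nor an ammonium leaving group present. It comes back to the route at 17 directly and makes no new compound (F0).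

Further compounds
F1 | step 5 | N-methyl-N-[(1R)-1-(2,4,6-trimethoxyphenyl)but-3-en-1-yl]prop-2-enamide | C=CC(=O)N(C)[C@H](CC=C)c1c(OC)cc(OC)cc1OC
F2 | step 5 | (6R)-1-methyl-6-(2,4,6-trimethoxyphenyl)-5,6-dihydropyridin-2(1H)-one | CN1C(=O)C=CC[C@@H]1c1c(OC)cc(OC)cc1OC
F3 | step 5 | (6R)-1-methyl-6-(2,4,6-trimethoxyphenyl)piperidin-2-one | CN1C(=O)CCC[C@@H]1c1c(OC)cc(OC)cc1OC
F4 | step 6 | [2,4,6-trimethoxy-3-[(2R)-1-methylpiperidin-2-yl]phenyl]lithium | [Li]c1c(OC)cc(OC)c([C@H]2CCCCN2C)c1OC
F0 | step 8 | none | none
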